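Assumptions: atom labels follow germacranolide numbering (C1 ketone, C3 OMe carbon, C4 CHMe, C6 lactone carbinol, C7 ring-fusion CH, C8 angelate carbinol, C10 acetoxy carbon, C11–C13 acrylate unit). A one-flask sequence counts as one step. Quoted selectivities are expectations, not measured values.

## Retrosynthetic overview
1. The angelate goes on last. The ten-membered ring is closed at C7–C8 by a visible-light, Cr-catalysed allylation of the C8 aldehyde by a 3-(bromomethyl)butenolide. This step sets C7 and C8 and unveils the exo-methylene lactone.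
2. The open chain is cut at C2–C3 by a Mukaiyama acetal aldol. It delivers the 3-OMe directly, with C3 set by Felkin control from C4.
3. West half: C6 is bought in (R)-epichlorohydrin. C4 is relayed from C6 by cis-hydrogenation of a temporary α-methylene-γ-lactone.
4. East half: C10 comes from (S)-lactic acid by self-regeneration of the stereocentre (allylation of its pivalaldehyde acetal).
5. Ring order: temporary γ-lactone, then butenolide (by RCM), then ten-membered carbocycle.

## West half

**Step 1**
Reactants: 1, (R)-epichlorohydrin
Product: 2, (R)-1-chloropent-4-yn-2-ol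
Conditions: HC≡CLi (acetylene, n-BuLi), BF3·OEt2, THF, −78 °C
Reagents that add atoms: acetylene, C#C
Why: BF3-assisted SN2 opening of the epoxide at its CH2 terminus (Yamaguchi alkynylation) leaves the bought C6 stereocentre untouched.

**Step 2**
Reactants: 2
Product: 3, (R)-5-(chloromethyl)-3-methylideneoxolan-2-one
Conditions: PdCl2 (5 mol %), PPh3, SnCl2, CO (3 atm), MeCN, 65 °C
Reagents that add atoms: carbon monoxide, [C-]#[O+]
Why: Pd-catalysed cyclocarbonylation of a homopropargylic alcohol (Norton type) gives the α-methylene-γ-lactone without touching C6 or the alkyl chloride.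

**Step 3**
Reactants: 3
Product: 4, (3R,5R)-5-(chloromethyl)-3-methyloxolan-2-one (cis)
Conditions: H2 (1 atm), 5 % Rh/Al2O3, EtOAc, rt
Reagents that add atoms: none
Why: In this heterogeneous hydrogenation H2 adds to the face opposite the C6 CH2Cl group, so the new methyl ends up cis to it and C4 is set as R (expected about 9:1).

**Step 4**
Reactants: 4
Product: 5, methyl (2R)-2-methyl-3-[(2R)-oxiran-2-yl]propanoate
Conditions: K2CO3, MeOH, 0 °C to rt
Reagents that add atoms: methanol, CO
Why: Lactone methanolysis releases the C6 alkoxide, which closes irreversibly on CH2Cl (Bartlett halolactone-to-epoxy-ester switch), retaining C6 and leaving the ester α-centre C4 intact under mild base.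

**Step 5**
Reactants: 5
Product: 6, (2R)-2-[(2R)-3,3-dimethoxy-2-methylpropyl]oxirane
Conditions: DIBAL-H (1.05 equiv), CH2Cl2, −78 °C; MeOH quench, then HC(OMe)3, PPTS (5 mol %), 0 °C to rt (one flask)
Reagents that add atoms: trimethyl orthoformate, COC(OC)OC; methanol, CO
Why: Partial ester reduction followed by immediate mild acetalisation never exposes the α-chiral aldehyde to base, and a terminal epoxide tolerates PPTS.

**Step 6**
Reactants: 6
Product: 7, (3R,5R)-6,6-dimethoxy-5-methylhex-1-en-3-ol
Conditions: Me3S+ I− (4 equiv), n-BuLi (3.9 equiv), THF, −10 °C to rt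
Reagents that add atoms: trimethylsulfonium iodide, C[S+](C)C.[I-]
Why: Dimethylsulfonium methylide opens the epoxide at its terminus and loses Me2S (one-carbon epoxide-to-allylic-alcohol homologation), so the C6–O bond is never broken.

**Step 7**
Reactants: 7; 8, 2-(bromomethyl)acrylic acid
Product: 9, (3R,5R)-6,6-dimethoxy-5-methylhex-1-en-3-yl 2-(bromomethyl)prop-2-enoate
Conditions: DIC, DMAP (5 mol %), CH2Cl2, −10 °C
Reagents that add atoms: 2-(bromomethyl)acrylic acid, C=C(CBr)C(=O)O
Why: Steglich esterification acylates O6 with retention, and low temperature with little DMAP avoids attack on the allylic bromide.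

**Step 8**
Reactants: 9
Product: 10, (5R)-3-(bromomethyl)-5-[(2R)-3,3-dimethoxy-2-methylpropyl]furan-2(5H)-one
Conditions: Hoveyda–Grubbs II (5 mol %), 1,4-benzoquinone (10 mol %), toluene (5 mM), 80 °C
Reagents that add atoms: none
Why: Ring-closing metathesis of the acrylate with the only other alkene gives the five-membered butenolide (loss of ethylene) and carries the allylic bromide into place.

## East half

**Step 9**
Reactants: 11, (S)-lactic acid
Product: 12, (2S,5S)-2-tert-butyl-5-methyl-1,3-dioxolan-4-one (cis)
Conditions: t-BuCHO, p-TsOH (cat.), pentane, Dean–Stark; recrystallise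
Reagents that add atoms: pivalaldehyde, CC(C)(C)C=O
Why: Seebach acetalisation stores the lactic acid chirality in the new acetal centre, and the cis isomer is purified by crystallisation.

**Step 10**
Reactants: 12
Product: 13, (2S,5R)-2-tert-butyl-5-methyl-5-(prop-2-enyl)-1,3-dioxolan-4-one
Conditions: LDA, THF, −78 °C; allyl bromide, −78 to −30 °C
Reagents that add atoms: allyl bromide, C=CCBr
Why: The enolate is alkylated anti to the tert-butyl group (self-regeneration of stereocentres), so allyl replaces H with retention and C10 is set as R.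

**Step 11**
Reactants: 13
Product: 14, (3R)-3-hydroxy-3-methylhex-5-en-2-one
Conditions: MeLi (1.05 equiv), Et2O, −78 °C; AcOH quench, aqueous work-up
Reagents that add atoms: methyllithium, [Li]C
Why: Single addition to the dioxolanone carbonyl gives a tetrahedral adduct stable at −78 °C, which collapses on work-up to the methyl ketone with loss of pivalaldehyde and leaves quaternary C10 unaffected.

**Step 12**
Reactants: 14
Product: 15, (3R)-3-methyl-2-oxohex-5-en-3-yl acetate
Conditions: Ac2O, Et3N, DMAP (10 mol %), CH2Cl2, rt
Reagents that add atoms: acetic anhydride, CC(=O)OC(C)=O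
Why: DMAP-catalysed acylation installs the final tertiary acetate early, which avoids any protecting group.

**Step 13**
Reactants: 15
Product: 16, (3R)-3-methyl-2-[(trimethylsilyl)oxy]hexa-1,5-dien-3-yl acetate
Conditions: TMSOTf, Et3N, CH2Cl2, 0 °C
Reagents that add atoms: trimethylsilyl triflate, C[Si](C)(C)OS(=O)(=O)C(F)(F)F
Why: Soft enolisation can only go toward C2 because C10 is quaternary, so a single silyl enol ether forms.

## Union and endgame

**Step 14**
Reactants: 10; 16
Product: 17, (4R,7R,8R)-9-[(2R)-4-(bromomethyl)-5-oxo-2,5-dihydrofuran-2-yl]-7-methoxy-4,8-dimethyl-5-oxonon-1-en-4-yl acetate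
Conditions: TMSOTf (10 mol %), CH2Cl2, −78 °C
Reagents that add atoms: none beyond 10 and 16
Why: In this Mukaiyama acetal aldol the methyl oxocarbenium ion at C3 is attacked anti to the C5 chain (Felkin–Anh), giving the 3,4-syn β-methoxy ketone with C3 as R (expected about 5:1, separable).

**Step 15**
Reactants: 17
Product: 18, (3R,6R,7R)-8-[(2R)-4-(bromomethyl)-5-oxo-2,5-dihydrofuran-2-yl]-6-methoxy-3,7-dimethyl-1,4-dioxooctan-3-yl acetate
Conditions: O3, pyridine (3 equiv), CH2Cl2, −78 °C (Sudan III end point); used crude
Reagents that add atoms: ozone, [O-][O+]=O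
Why: Ozone cleaves only the electron-rich terminal alkene (the butenolide C=C is deactivated), and the pyridine variant needs no phosphine or sulfide that would alkylate on the allylic bromide.

**Step 16 (key step)**
Reactants: 18
Product: 19, (3R,4R,6R,7R,8S,10R)-10-acetoxy-8-hydroxy-3-methoxy-1-oxogermacr-11(13)-en-12,6-olide (8α-OH, trans-fused lactone)
Conditions: 4CzIPN (2 mol %), CrCl3·3THF (15 mol %), Hantzsch ester (2.2 equiv), TMSCl (2 equiv), 2,6-di-tert-butyl-4-methylpyridine (2 equiv), THF; 18 added over 10 h to 2 mM final, 456 nm LEDs, 20 °C; then citric acid, MeOH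
Reagents that add atoms: none
Why: Proposed new method: photoexcited 4CzIPN, reductively quenched by the Hantzsch ester, continuously reduces Cr(III) to Cr(II), which converts the allylic bromide (via the allyl radical) into a C13-bound allyl–Cr(III) that adds through C7 to the tethered aldehyde in a chair transition state, anti to the C5 chain on the butenolide (trans lactone, C7) and with C9 equatorial on an E-locked allyl unit (anti adduct, 8α-O), while TMSCl turns Cr over and traps O8 before translactonisation and photon-limited generation keeps the allyl metal at pseudo-high dilution; Cr–allyls ignore the hindered C1 ketone; the closest known reactions are Zn Barbier additions of 3-(bromomethyl)butenolides to aldehydes, stoichiometric CrCl2 (NHK) macrocyclisations to germacranolides, and intermolecular photoredox/Cr or Ti allylation of aldehydes, none of which has been run as a macrocyclisation or with a bromomethylbutenolide.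

**Step 17**
Reactants: 19; 20, angelic acid
Product: 21, target
Conditions: 20, 2,4,6-trichlorobenzoyl chloride, Et3N, toluene, rt, filter; then 19, toluene, 75 °C
Reagents that add atoms: angelic acid, C/C=C(/C)C(=O)O
Why: Acylation through the Yamaguchi-type mixed anhydride without DMAP esterifies the only free hydroxyl with retention at C8 and without Z-to-E (tiglate) isomerisation or translactonisation.

## Compound list

| No. | Name | SMILES | Role |
|---|---|---|---|
| 1 | (R)-epichlorohydrin | ClC[C@H]1CO1 | starting material |
| 2 | (R)-1-chloropent-4-yn-2-ol | C#CC[C@@H](O)CCl | intermediate |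
| 3 | (R)-5-(chloromethyl)-3-methylideneoxolan-2-one | C=C1C[C@H](CCl)OC1=O | intermediate |
| 4 | (3R,5R)-5-(chloromethyl)-3-methyloxolan-2-one | C[C@@H]1C[C@H](CCl)OC1=O | intermediate |
| 5 | methyl (2R)-2-methyl-3-[(2R)-oxiran-2-yl]propanoate | COC(=O)[C@H](C)C[C@@H]1CO1 | intermediate |
| 6 | (2R)-2-[(2R)-3,3-dimethoxy-2-methylpropyl]oxirane | COC(OC)[C@H](C)C[C@@H]1CO1 | intermediate |
| 7 | (3R,5R)-6,6-dimethoxy-5-methylhex-1-en-3-ol | COC(OC)[C@H](C)C[C@@H](O)C=C | intermediate |
| 8 | 2-(bromomethyl)acrylic acid | C=C(CBr)C(=O)O | starting material |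
| 9 | (3R,5R)-6,6-dimethoxy-5-methylhex-1-en-3-yl 2-(bromomethyl)prop-2-enoate | COC(OC)[C@H](C)C[C@@H](OC(=O)C(=C)CBr)C=C | intermediate |
| 10 | (5R)-3-(bromomethyl)-5-[(2R)-3,3-dimethoxy-2-methylpropyl]furan-2(5H)-one | COC(OC)[C@H](C)C[C@H]1OC(=O)C(CBr)=C1 | intermediate |
| 11 | (S)-lactic acid | C[C@H](O)C(=O)O | starting material |
| 12 | (2S,5S)-2-tert-butyl-5-methyl-1,3-dioxolan-4-one | C[C@@H]1O[C@H](C(C)(C)C)OC1=O | intermediate |
| 13 | (2S,5R)-2-tert-butyl-5-methyl-5-(prop-2-enyl)-1,3-dioxolan-4-one | C=CC[C@@]1(C)O[C@H](C(C)(C)C)OC1=O | intermediate |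
| 14 | (3R)-3-hydroxy-3-methylhex-5-en-2-one | CC(=O)[C@](C)(O)CC=C | intermediate |
| 15 | (3R)-3-methyl-2-oxohex-5-en-3-yl acetate | CC(=O)[C@](C)(OC(C)=O)CC=C | intermediate |
| 16 | (3R)-3-methyl-2-[(trimethylsilyl)oxy]hexa-1,5-dien-3-yl acetate | C=C(O[Si](C)(C)C)[C@](C)(OC(C)=O)CC=C | intermediate |
| 17 | coupled β-methoxy ketone (terminal alkene) | O=C1O[C@H](C[C@@H](C)[C@H](OC)CC(=O)[C@](C)(OC(C)=O)CC=C)C=C1CBr | intermediate |
| 18 | seco aldehyde | O=C1O[C@H](C[C@@H](C)[C@H](OC)CC(=O)[C@](C)(OC(C)=O)CC=O)C=C1CBr | intermediate |
| 19 | 10α-acetoxy-8α-hydroxy-3α-methoxy-1-oxogermacr-11(13)-en-12,6α-olide | C=C1C(=O)O[C@@H]2C[C@@H](C)[C@H](OC)CC(=O)[C@](C)(OC(C)=O)C[C@H](O)[C@@H]12 | intermediate |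
| 20 | angelic acid, (Z)-2-methylbut-2-enoic acid | C/C=C(/C)C(=O)O | starting material |
| 21 | target (3R,4R,6R,7S,8S,10R) | C=C1C(=O)O[C@@H]2C[C@@H](C)[C@H](OC)CC(=O)[C@](C)(OC(C)=O)C[C@H](OC(=O)/C(C)=C\C)[C@@H]12 | target |

## Step count
- Total steps: 17
- Longest linear sequence: 12 (steps 1–8, then 14–17)

## Three steps most likely to fail
1. **Step 16, the new photoredox/Cr macro-allylation.** The risks are oligomerisation, protodehalogenation, formation of the cis-lactone or the C8 epimer, and E1cB loss of the β-acetate.
   Fallback (known chemistry, different closure bond):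
   - Form C7–C8 intermolecularly by the established Zn/aq NH4Cl Barbier reaction of 10 with the aldehyde obtained by ozonolysis of 15.
   - Angeloylate O8.
   - Close the ring at C2–C3 by an intramolecular TMSOTf Mukaiyama acetal aldol at high dilution.
2. **Step 14, Felkin selectivity of the acetal aldol.** The risks are a low C3 ratio and MeOH elimination.
   Fallback: hydrolyse 10 to the aldehyde and run a closed-transition-state boron aldol with the dicyclohexylboron enolate of 15. Then methylate the C3 hydroxyl separately with Me3OBF4 and Proton Sponge.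
3. **Step 8, RCM to a trisubstituted butenolide bearing CH2Br.** The risks are slow closure and catalyst death.
   Fallback: drop metathesis and build the ring by carbonylation. Open epoxide 6 with lithium acetylide and carry out the Pd-catalysed cyclocarbonylation used in step 2 to give the α-methylene lactone. Then apply Br2 followed by Et3N (addition–elimination with transposition) to reach 10.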